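- In a one-step world, starting material meets reagent, gives first product and stops, so more equivalents merely reach the same end sooner.

the same everywhere: starting material 0.13 M

| run | reagent | remark | time |
|---|---|---|---|
| Wednesday's | 1.5 equiv | run made earlier |  |
| Monday's | 3.5 equiv | run made earlier |  |
| red | 1.20 equiv |  | 12 min |
| blue | 2.00 equiv |  | 12 min |
| green | 3.00 equiv |  | 12 min |

| run | time / min | double product / % | first product / % | starting material / % |
|---|---|---|---|---|
| Wednesday's | 0.667 | 0 | 10 | 83 |
| Wednesday's | 2.00 | 0 | 24 | 57 |
| Wednesday's | 3.00 | 0 | 26 | 41 |
| Wednesday's | 5.00 | 1 | 38 | 27 |
| Wednesday's | 8.00 | 3 | 45 | 17 |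
| Wednesday's | 10.0 | 4 | 47 | 10 |
| Wednesday's | 12.0 | 3 | 48 | 8 |
| Monday's | 1.00 | 1 | 29 | 53 |
| Monday's | 1.33 | 3 | 32 | 41 |
| Monday's | 2.00 | 2 | 41 | 31 |
| Monday's | 3.00 | 3 | 46 | 18 |
| Monday's | 5.00 | 4 | 54 | 11 |
| Monday's | 8.00 | 9 | 54 | 4 |
| Monday's | 12.0 | 15 | 51 | 0 |

(standard deviation of a reading: 1.5 percentage points)

- a reading or a percentage of first product counts all its forms, free or not
- a reading of starting material is of its free form alone

- The simulated runs are not that world. After 12.0 min, Wednesday's run shows 8% starting material, 48% first product and 3% double product, so 41.0% of the charge is in none of the three readings.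
- Monday's run differs from Wednesday's in its equivalents, 3.5 equiv against 1.5 equiv. At the same time it reads 51% first product against 48%, but its double product reads 5.00 times as large on 2.33 times the equivalents, which I take as a sign that double product needs reagent in two passes.
- I read 1.90 for n, the logarithm of the ratio of double product between two runs over the logarithm of the ratio of their equivalents, at equal time and concentration: the reagent exponent, an apparent order. Wednesday's reading carries a scatter of 1.5 percentage points, so n is rough.

1. how much double product is there at the end, in percent of the starting material charged: for each flask in turn (red, blue, green)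

- Scaling Monday's reading by the ratio of equivalents raised to n, I expect 1.96% in red, 5.18% in blue and 11.2% in green. Red has fewer equivalents than Wednesday's run, and my figure for red stands below Wednesday's reading.
- The forecast gives 2.7%, 6% and 11.5%, holding that part of the consumed starting material “is locked away or diverted”. In red it stands above mine, and in blue too.

- The flasks give 1.98%, 5.53% and 11.3%, and the forecast is right within its margin; n gave 1.96% for red's 1.98% and 11.2% for green's 11.3%.

    reagent + first product → double product + released group (k = 0.00140 M⁻¹ s⁻¹)
    starting material + released group → side product (k = 0.0720 M⁻¹ s⁻¹)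
    starting material + reagent → first product + released group (k = 0.0140 M⁻¹ s⁻¹)
    starting material + first product ⇌ idle adduct, settled at all times (K = 21.0 M⁻¹)

- In red at 12.0 min, starting material has a half-life of 8.8 min by the step with reagent and 7.4 min by the step with released group, and side product stands at 30.9% beside 43.6% first product. Reagent in red then reacts 3.8 times as fast with starting material as with first product, with double product at 1.98%.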